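**Strategy.** The route rests on disconnecting the C12–C13 bond, so that ring C is closed last onto a spiro-fused ring D. The precursor is the finished ring A/B lactone carrying a 2-(nosyloxy)ethyl chain at C9 and a spiro 3-methylenecyclopentane at C8. In acid the methylene moves into the ring to the C13=C16 trisubstituted alkene; C13 then displaces the sulfonate at C12 and water traps the C16 tertiary cation. One operation closes ring C, completes the bicyclo[3.2.1]octane, sets C13 and C16 and installs the C16 methyl carbinol. The step exploits the tertiary carbinol C16 (OH, C17 methyl) adjacent to C13 in ring D, the signature of a Markovnikov cation.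

Key step: step 15

Remark: gibberellane numbering is used throughout (C7 = carboxyl carbon on C6, C17 = methyl on C16, C18 = methyl on C4, C19 = lactone carbonyl; α = the face of ring B that carries C11, β = the face of the hydrogen on C9). The C4 centre of 16 and 17 is left undefined because both epimers give the same lactone enolate in step 12.

Step 1
Reactants: 1 (3aR,4S,5R,6aS)-5-hydroxy-4-(hydroxymethyl)hexahydro-2H-cyclopenta[b]furan-2-one (commercial bicyclic lactone diol; supplies C5, C6, C8–C12 and C14)
Product: 2 primary tosylate of 1 (C14–OTs, secondary C6–OH free)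
Conditions: TsCl (1.05 equiv), pyridine, CH2Cl2, 0 °C
Reagents that add atoms: p-toluenesulfonyl chloride, Cc1ccc(cc1)S(Cl)(=O)=O
Why: Selective sulfonylation, since the primary alcohol reacts much faster than the ring secondary alcohol; no stereocentre is touched.

Step 2
Reactants: 2 primary tosylate
Product: 4 (3aR,6aS)-4-methylidenetetrahydro-2H-cyclopenta[b]furan-2,5(3H)-dione, via keto tosylate 3 (not isolated)
Conditions: DMP (triacetoxy periodinane, 1.2 equiv), CH2Cl2, 0 °C to rt; then Et3N (1.5 equiv), 0 °C; used crude
Reagents that add atoms: none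
Why: Periodinane oxidation gives the β-tosyloxy ketone, which should lose tosylate by E1cB elimination through the C8 enolate to the exocyclic enone (C6 ketone, C8=C14); C9 and C10 keep their configuration.

Step 3
Reactants: 4 exocyclic enone; 5 2-[(trimethylsilyl)methyl]allyl acetate
Product: 6 spiro ketone (C6 ketone, C12→C10 lactone, spiro 3-methylenecyclopentane at C8 with C15 on the β face and C14 on the α face)
Conditions: Pd(OAc)2 (5 mol%), P(OiPr)3 (30 mol%), THF, 65 °C
Reagents that add atoms: none
Why: Palladium-catalysed trimethylenemethane [3+2] cycloaddition (zerovalent palladium formed in situ): the zwitterion adds to the exocyclic CH2 (C14) and the C8 enolate closes onto the π-allyl terminus from the convex face of the cis-fused bicycle, anti to the C9 substituent, which sets C8.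

Step 4
Reactants: 6 spiro ketone
Product: 7 enol triflate (C5=C6–OTf)
Conditions: Tf2O (1.3 equiv), 2,6-di-tert-butyl-4-methylpyridine (1.5 equiv), CH2Cl2, 0 °C to rt
Reagents that add atoms: trifluoromethanesulfonic anhydride, O=S(=O)(OS(=O)(=O)C(F)(F)F)C(F)(F)F
Why: Enol triflate formation under non-enolate conditions, which should avoid E1cB loss of the β-acyloxy group at C10; only C5 carries α-hydrogens, so one regioisomer is possible.

Step 5
Reactants: 7 enol triflate
Product: 8 diol (C12 primary alcohol, C10 secondary allylic alcohol)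
Conditions: LiBH4 (2 equiv), THF, 0 °C to rt
Reagents that add atoms: none
Why: Chemoselective hydride reduction of the lactone to the diol; the vinyl triflate and the 1,1-disubstituted alkene should be inert.

Step 6
Reactants: 8 diol
Product: 9 C12 tert-butyldiphenylsilyl ether
Conditions: TBDPSCl (1.05 equiv), imidazole, CH2Cl2, 0 °C
Reagents that add atoms: tert-butyl(chloro)diphenylsilane, CC(C)(C)[Si](Cl)(c1ccccc1)c1ccccc1
Why: Selective silylation, the bulky silyl chloride discriminating the primary from the hindered secondary alcohol.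

Step 7
Reactants: 9 silyl ether
Product: 10 benzyl enoate (C5=C6–CO2Bn, C10–OH)
Conditions: Pd(OAc)2 (5 mol%), Ph2P(CH2)3PPh2 (6 mol%), CO (1 atm), BnOH (5 equiv), Et3N (2 equiv), DMF, 60 °C
Reagents that add atoms: carbon monoxide, [C-]#[O+]; benzyl alcohol, OCc1ccccc1
Why: Palladium-catalysed alkoxycarbonylation of the vinyl triflate (oxidative addition to zerovalent palladium, CO insertion, alcoholysis) installs C7 with the double bond fixed at C5=C6.

Step 8
Reactants: 10 allylic alcohol
Product: 11 keto enoate (C10 ketone conjugated to C5=C6–CO2Bn)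
Conditions: DMP (1.2 equiv), CH2Cl2, 0 °C; used at once
Reagents that add atoms: none
Why: Periodinane oxidation of the allylic alcohol under neutral conditions, chosen so that the C9 centre, now α to the ketone, is not epimerised.

Step 9
Reactants: 11 keto enoate; 12 [2-(1,3-dioxolan-2-yl)ethyl]magnesium bromide (commercial THF solution); 13 propionic anhydride
Product: 15 C10 tertiary propionate, via magnesium alkoxide 14 (not isolated)
Conditions: 12 (1.5 equiv), LaCl3·2LiCl (0.3 equiv), THF, −78 °C; then 13 (3 equiv), DMAP (0.2 equiv), −78 °C to rt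
Reagents that add atoms: none
Why: Grignard 1,2-addition (the lanthanum salt suppresses enolisation and conjugate addition) anti to the C9 side chain sets C10 with the C1–C3 chain on the β face and oxygen on the α face, cis to C11, and the alkoxide is acylated in the flask.

Step 10
Reactants: 15 propionate
Product: 16 cis-fused 19,10-γ-lactone (C4–C5 bond made, C4–H, C6–CO2Bn β)
Conditions: LiN(iPr)2 (1.2 equiv), THF, −78 to −30 °C; AcOH; then DBU (0.2 equiv), toluene, rt
Reagents that add atoms: none
Why: Intramolecular Michael addition (5-exo-trig) of the propionate enolate to C5, the β-carbon of the enoate; the tether through the α oxygen on C10 forces α-face delivery (C5 set, cis lactone), and DBU equilibrates C6 to the ester trans to C4.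

Step 11
Reactants: 16 lactone acetal
Product: 17 C3 aldehyde
Conditions: 1 M HCl, THF, rt
Reagents that add atoms: water, O
Why: Acid hydrolysis of the dioxolane; the silyl ether, the benzyl ester and the exocyclic alkene should survive dilute acid at room temperature.

Step 12
Reactants: 17 aldehyde
Product: 18 ring A aldol product (3β-OH, C4 quaternary)
Conditions: KOtBu (0.3 equiv), t-BuOH/THF (1:4), −20 °C, quenched with AcOH at full conversion
Reagents that add atoms: none
Why: Intramolecular aldol addition of the lactone enolate to the aldehyde closes ring A; C4 is fixed by the bridged geometry, and the 3β (axial) alcohol is expected under kinetic control from an open transition state with the potassium counter-ion, with C–O anti to the lactone carbonyl.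

Step 13
Reactants: 18 silyl ether
Product: 19 diol (C12–OH, C3–OH)
Conditions: Bu4NF (2 equiv), AcOH (2 equiv), THF, rt
Reagents that add atoms: none
Why: Fluoride desilylation, buffered with acetic acid so that the β-hydroxy lactone does not undergo retro-aldol epimerisation.

Step 14
Reactants: 19 diol
Product: 20 C12 4-nitrobenzenesulfonate
Conditions: 4-O2NC6H4SO2Cl (1.1 equiv), Et3N (1.5 equiv), DMAP (5 mol%), CH2Cl2, 0 °C
Reagents that add atoms: 4-nitrobenzenesulfonyl chloride, O=S(=O)(Cl)c1ccc(cc1)[N+](=O)[O-]
Why: Selective sulfonylation of the primary alcohol; the axial C3 alcohol next to quaternary C4 should react far more slowly.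

Step 15
Reactants: 20 nosylate
Product: 22 benzyl ester of the target gibberellin, via endocyclic alkene 21 (not isolated)
Conditions: TsOH·H2O (0.2 equiv), (CF3)2CHOH/H2O (4:1), rt then 60 °C
Reagents that add atoms: water, O
Why: TsOH protonates the exocyclic C16=C17 bond of 20 and the C16 cation loses a C13 proton to give the endocyclic trisubstituted alkene 21 (in equilibrium with its C15=C16 isomer); C13 of 21 then attacks C12 from the rear with loss of nosylate, and the resulting bicyclo[3.2.1]octyl C16 cation is trapped by water. The closest known reaction type is the solvolytic cation–olefin (π-participation) cyclisation of alkenyl arenesulfonates in ionising, weakly nucleophilic solvents, ending in Markovnikov hydration. Ring C (C8–C9–C11–C12–C13–C14) closes in a 6-exo mode, C13 attacking C12 with the C16 end of the π bond left outside the new ring. C13 is fixed by the tether, because only the C14 arm that is cis to C11 on ring B can reach C12, and C16 is fixed by water attacking the exo face, anti to the newly formed C12–C13 bond, which puts OH exo and the methyl endo. The step needs site selectivity between the interconverting alkene isomers and Markovnikov orientation; closure through C15 would demand a trans-fused bicyclo[3.3.0]octane and attack through C16 a secondary cation, so the equilibrating mixture should drain through 21 only.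

Step 16
Reactants: 22 benzyl ester of the target gibberellin
Product: 23 target gibberellin (free C7 acid)
Conditions: H2 (1 atm), Pd/C (10% palladium on carbon), EtOAc, rt
Reagents that add atoms: none
Why: Hydrogenolysis of the benzyl ester; no alkene remains, and the lactone and both alcohols are inert, so no stereocentre is at risk.

**Compound list**

1 | (3aR,4S,5R,6aS)-5-hydroxy-4-(hydroxymethyl)hexahydro-2H-cyclopenta[b]furan-2-one | O=C1O[C@H]2C[C@@H](O)[C@H](CO)[C@H]2C1 | starting material
2 | primary tosylate of 1 | O=C1O[C@H]2C[C@@H](O)[C@H](COS(=O)(=O)c3ccc(C)cc3)[C@H]2C1 | intermediate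
3 | keto tosylate (C6 ketone, C8–CH2OTs) | O=C1O[C@H]2CC(=O)[C@H](COS(=O)(=O)c3ccc(C)cc3)[C@H]2C1 | intermediate
4 | (3aR,6aS)-4-methylidenetetrahydro-2H-cyclopenta[b]furan-2,5(3H)-dione | O=C1O[C@H]2CC(=O)C(=C)[C@H]2C1 | intermediate
5 | 2-[(trimethylsilyl)methyl]allyl acetate | CC(=O)OCC(=C)C[Si](C)(C)C | starting material
6 | spiro ketone (lactone, C6 ketone, spiro 3-methylenecyclopentane at C8) | O=C1O[C@H]2CC(=O)[C@@]3(CCC(=C)C3)[C@H]2C1 | intermediate
7 | enol triflate (C5=C6–OTf) | O=C1O[C@H]2C=C(OS(=O)(=O)C(F)(F)F)[C@@]3(CCC(=C)C3)[C@H]2C1 | intermediate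
8 | diol (C12–OH, C10–OH) enol triflate | OCC[C@H]1[C@@H](O)C=C(OS(=O)(=O)C(F)(F)F)[C@@]12CCC(=C)C2 | intermediate
9 | C12 tert-butyldiphenylsilyl ether of 8 | CC(C)(C)[Si](c1ccccc1)(c1ccccc1)OCC[C@H]1[C@@H](O)C=C(OS(=O)(=O)C(F)(F)F)[C@@]12CCC(=C)C2 | intermediate
10 | benzyl enoate with C10 allylic alcohol | CC(C)(C)[Si](c1ccccc1)(c1ccccc1)OCC[C@H]1[C@@H](O)C=C(C(=O)OCc3ccccc3)[C@@]12CCC(=C)C2 | intermediate
11 | keto enoate (C10 ketone) | CC(C)(C)[Si](c1ccccc1)(c1ccccc1)OCC[C@H]1C(=O)C=C(C(=O)OCc3ccccc3)[C@@]12CCC(=C)C2 | intermediate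
12 | [2-(1,3-dioxolan-2-yl)ethyl]magnesium bromide | Br[Mg]CCC1OCCO1 | starting material
13 | propionic anhydride | CCC(=O)OC(=O)CC | starting material
14 | bromomagnesium C10 alkoxide | CC(C)(C)[Si](c1ccccc1)(c1ccccc1)OCC[C@H]1[C@](O[Mg]Br)(CCC3OCCO3)C=C(C(=O)OCc4ccccc4)[C@@]12CCC(=C)C2 | intermediate
15 | C10 tertiary propionate | CC(C)(C)[Si](c1ccccc1)(c1ccccc1)OCC[C@H]1[C@](OC(=O)CC)(CCC3OCCO3)C=C(C(=O)OCc4ccccc4)[C@@]12CCC(=C)C2 | intermediate
16 | cis-fused 19,10-lactone with C3 dioxolane (C4 undefined) | CC1C(=O)O[C@]2(CCC3OCCO3)[C@H](CCO[Si](c4ccccc4)(c5ccccc5)C(C)(C)C)[C@]6(CCC(=C)C6)[C@@H](C(=O)OCc7ccccc7)[C@H]12 | intermediate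
17 | C3 aldehyde lactone (C4 undefined) | CC1C(=O)O[C@]2(CCC=O)[C@H](CCO[Si](c3ccccc3)(c4ccccc4)C(C)(C)C)[C@]5(CCC(=C)C5)[C@@H](C(=O)OCc6ccccc6)[C@H]12 | intermediate
18 | ring A aldol product (3β-OH), C12 silyl ether | C[C@@]12C(=O)O[C@]3(CC[C@@H]1O)[C@H](CCO[Si](c4ccccc4)(c5ccccc5)C(C)(C)C)[C@]6(CCC(=C)C6)[C@@H](C(=O)OCc7ccccc7)[C@@H]32 | intermediate
19 | C12 primary alcohol (3,12-diol) | C[C@@]12C(=O)O[C@]3(CC[C@@H]1O)[C@H](CCO)[C@]4(CCC(=C)C4)[C@@H](C(=O)OCc5ccccc5)[C@@H]32 | intermediate
20 | C12 4-nitrobenzenesulfonate (exocyclic methylene in ring D) | C[C@@]12C(=O)O[C@]3(CC[C@@H]1O)[C@H](CCOS(=O)(=O)c4ccc(cc4)[N+](=O)[O-])[C@]5(CCC(=C)C5)[C@@H](C(=O)OCc6ccccc6)[C@@H]32 | intermediate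
21 | endocyclic C13=C16 alkene isomer of 20 | C[C@@]12C(=O)O[C@]3(CC[C@@H]1O)[C@H](CCOS(=O)(=O)c4ccc(cc4)[N+](=O)[O-])[C@]5(CC=C(C)C5)[C@@H](C(=O)OCc6ccccc6)[C@@H]32 | intermediate
22 | benzyl ester of the target gibberellin (C7 benzyl ester of 23) | C[C@@]12C(=O)O[C@]3(CC[C@@H]1O)[C@@H]1CC[C@@H]4C[C@]1(C[C@@]4(C)O)[C@@H](C(=O)OCc5ccccc5)[C@@H]32 | intermediate
23 | target gibberellin: 3β,16-dihydroxy 19,10-lactone 7-carboxylic acid with saturated ring D (16-OH exo, C17 methyl endo) | C[C@@]12C(=O)O[C@]3(CC[C@@H]1O)[C@@H]1CC[C@@H]4C[C@]1(C[C@@]4(C)O)[C@@H](C(=O)O)[C@@H]32 | target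

**Step count and risk**

Total step count: 16. Longest linear sequence: 16 steps, from compound 1.

Steps most likely to fail:

Step 15 (key step). Ionisation of the primary sulfonate with π-participation may be slower than the acid-driven side processes of the tertiary cation: Wagner–Meerwein reorganisation, elimination back to alkenes, or interception by the C7 ester carbonyl. The fallback avoids carbocations and closes the same bond by enolate alkylation. It sets out from 20. Ozonolysis of the exocyclic methylene (O3, CH2Cl2/MeOH, −78 °C; Me2S) should give the C16 ketone nosylate F1. LiN(SiMe3)2 (2.2 equiv, THF, −78 to 0 °C) should then alkylate the C13 enolate with C12 to give the bicyclo[3.2.1]octan-16-one F2; the C15 enolate could only close a trans-fused five-membered ring. Lombardo methylenation (Zn, CH2Br2, TiCl4) should give the 16-methylidene benzyl ester F3. Mukaiyama hydration (Co(acac)2, PhSiH3, O2, THF), with exo-face oxygen capture by the C16 radical, returns to the route at 22.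

Step 10. The ester enolate must react through the disfavoured s-cis ester conformer. Cyclisation may therefore be slow enough for sigmatropic rearrangement of the allylic ester enolate or intermolecular condensation to compete. The fallback is a radical conjugate addition. It sets out from alkoxide 14, generated as in step 9 and quenched with 2-bromopropionyl bromide instead of 13, to give the α-bromopropionate F4. Slow addition of Bu3SnH with AIBN in toluene at 80 °C should effect 5-exo radical cyclisation onto C5 and hydrogen transfer to the C6 radical. After the same DBU equilibration the route is rejoined at 16.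

Step 12. Facial control at C3 may be poor, and retro-aldol equilibration may move the product toward the equatorial 3α epimer; enolisation of the aldehyde may also divert material. The fallback sets C3 by reagent-controlled hydride delivery instead of aldol facial control. It sets out from 17. The aldol is run to equilibrium (KOtBu, t-BuOH/THF, rt), accepting the 3α-hydroxy epimer F5 together with 18. The mixture is oxidised with DMP to the single 3-ketone F6. K[BH(s-Bu)3] (THF, −78 °C) should attack from the less hindered equatorial direction to give the axial 3β alcohol, returning at 18.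

Further compounds
F1 | step 15 | C16 ketone nosylate (17-nor-16-oxo ring D, spiro) | C[C@@]12C(=O)O[C@]3(CC[C@@H]1O)[C@H](CCOS(=O)(=O)c4ccc(cc4)[N+](=O)[O-])[C@]5(CCC(=O)C5)[C@@H](C(=O)OCc6ccccc6)[C@@H]32
F2 | step 15 | 16-oxo-17-nor analogue of 22 (bicyclo[3.2.1]octan-16-one, benzyl ester) | C[C@@]12C(=O)O[C@]3(CC[C@@H]1O)[C@@H]1CC[C@@H]4C[C@]1(CC4=O)[C@@H](C(=O)OCc5ccccc5)[C@@H]32
F3 | step 15 | 16-methylidene analogue of 22 (exocyclic C16=C17 alkene, benzyl ester) | C[C@@]12C(=O)O[C@]3(CC[C@@H]1O)[C@@H]1CC[C@@H]4C[C@]1(CC4=C)[C@@H](C(=O)OCc5ccccc5)[C@@H]32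
F4 | step 10 | C10 tertiary 2-bromopropionate | CC(C)(C)[Si](c1ccccc1)(c1ccccc1)OCC[C@H]1[C@](OC(=O)C(C)Br)(CCC3OCCO3)C=C(C(=O)OCc4ccccc4)[C@@]12CCC(=C)C2
F5 | step 12 | 3α-hydroxy epimer of 18 | C[C@@]12C(=O)O[C@]3(CC[C@H]1O)[C@H](CCO[Si](c4ccccc4)(c5ccccc5)C(C)(C)C)[C@]6(CCC(=C)C6)[C@@H](C(=O)OCc7ccccc7)[C@@H]32
F6 | step 12 | 3-ketone of 18 | C[C@@]12C(=O)O[C@]3(CCC1=O)[C@H](CCO[Si](c4ccccc4)(c5ccccc5)C(C)(C)C)[C@]6(CCC(=C)C6)[C@@H](C(=O)OCc7ccccc7)[C@@H]32
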